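## The problem

Compound 15 is an achiral triaryl bis-ether of the phlorethol type. Its three benzene rings are held together only by two ether oxygens, which sit on the neighbouring carbons B1 and B2 of the central ring B. Ring A is a phloroglucinol unit bound through the carbon between two of its hydroxyls (a 2,4,6-trihydroxyphenoxy group on B1). Ring C is a pyrogallol-type unit bound through its C1 (a 3,4,5-trihydroxyphenoxy group on B2). With no stereocentre, the whole difficulty is regiochemical and lies in ring B: five contiguous oxygens of three kinds (ether to ring A at B1, ether to ring C at B2, hydroxyls at B3 to B5) and a single hydrogen at B6. Substitution on a preformed penta-oxygenated benzene cannot tell these oxygens apart. The B1–O–A linkage is also a tri-ortho-substituted ether between two electron-rich rings, the least favourable case for a coupling. The nine free hydroxyls, two triads of them vicinal, oxidise readily in air and faster under base, so they must travel as ethers and be released last under acidic, non-oxidising conditions; the diaryl ether bonds themselves are robust. The enabling feature is that B1 to B4 are four contiguous oxygen-bearing carbons, the pattern of squaric acid, while B5 (oxygen) and B6 (hydrogen) are the two carbons of a 1-alkoxyvinyl group. Ring expansion of the derived 4-(1-alkoxyvinyl)cyclobutenone then builds ring B with every oxygen in place and leaves the ketene-derived carbon B1 as the only free hydroxyl.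

## Retrosynthesis

**15 ⇒ 14 (nine O–alkyl bonds).** The last operation is removal of all protecting groups. Alkyl ethers are chosen because the squarate, the vinyl ether and both aryl building blocks bring them for free, and because one Lewis acid treatment cleaves eight methyl groups and one ethyl group together. Precursor 14 is air-stable and chromatographable, which 15 is not. The forward step must cleave nine C–O(alkyl) bonds without touching the two diaryl ether bonds.

**14 ⇒ 12 + 13 (the ether bond between the B1 oxygen and ring A).** Cutting on the ring A side of the oxygen leaves ring B as a phenol and ring A as 2-iodo-1,3,5-trimethoxybenzene 13. The opposite cut would need a halogen at B1 of a penta-oxygenated ring, with no selective way to install it. The chosen cut puts the halogen on the symmetric, purchasable ring and asks ring B only for a free hydroxyl at B1, which the ring-forming step delivers. The forward reaction is a copper-mediated diaryl ether coupling that must tolerate two ortho methoxy groups on the iodide.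

**12 ⇒ 9 (bond B1–B6, ring B).** Phenol 12 is the tautomer of cyclohexadienone 11, which opens in a retro-6π sense to the (Z)-dienylketene 10; this in turn is the ring-opened form of cyclobutenone 9. This one cut removes the benzene ring and all of its regiochemical problems. In 9 the positions of the four oxygens B1 to B4 are fixed by the four-membered ring, and B5 and B6 by the vinyl ether. Cutting ring B instead of ring A or ring C is preferred because rings A and C are symmetric and available as 13 and 4, whereas ring B is the only ring that cannot be bought or made by substitution chemistry. The forward step needs only heat, and the C4 oxygen of 9 must be capped (as a methyl ether) so that B4 and B1 emerge differentiated.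

**9 ⇒ 5 + 6 (the bond from C4 to the vinyl carbon, and the O–methyl bond at C4).** The quaternary carbon of 9 comes from 1,2-addition of 1-ethoxyvinyllithium 7, made from ethyl vinyl ether 6, to one carbonyl of the mixed squarate 5. The lithium alkoxide 8 is methylated in the same flask. The forward reaction must choose the carbonyl next to the methoxy-bearing carbon of 5. That carbonyl is conjugated to the aryloxy oxygen, the weaker donor of the two, and should therefore be the more electrophilic.

**5 ⇒ 3 + 4, 3 ⇒ 2 ⇒ 1 (the vinylic C–O bonds of the squarate).** The two different ether groups of 5 are introduced one at a time on squaric acid dichloride 2: methanol gives the ester chloride 3, then 3,4,5-trimethoxyphenol 4 displaces the remaining chloride. Each substitution deactivates the ring towards the next, so sequential addition–elimination can be stopped cleanly. Ring C is attached at this stage because its oxygen must sit on the squarate carbon that becomes B2. Dichloride 2 comes from squaric acid 1.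

## Roads not taken

**Alternative 1:** Ring C is cut at C1–C2 and C1–C6, back to 3,4,5-trimethoxypyrylium tetrafluoroborate A2 and the aryloxymethylphosphonium salt A3 derived from 2,3,4-trimethoxy-6-(2,4,6-trimethoxyphenoxy)phenol A4. In the forward step the ylide of A3 adds to C2 of A2, the 2H-pyran opens to a dienal, and a second deprotonation followed by intramolecular Wittig closure gives the nonamethyl ether A1.
- Merits: the full skeleton appears in the key step with uniform methyl protection, and only demethylation follows. In that respect it is tidier than the chosen plan, which ends with a hindered coupling and a mixed methyl/ethyl deprotection.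
- Weak points: the key step builds ring C, the easiest ring (it is commercial as 4). All the difficulty of ring B is pushed into A4, whose preparation needs the same hindered ring A ether plus a way to single out the B2 oxygen among four. A pyrylium ion unsubstituted at C2 and C6 is highly electrophilic and prone to hydrolysis, and the α-aryloxy ylide is non-stabilised and hindered.
- Comparison: the chosen plan spends its key step on the hard ring, which outweighs the cleaner endgame of this road.

**Alternative 2:** Ring C is cut at C2–C3 and C5–C6, back to 1,3-dimethoxyacetone A6 and the 2-aryloxy-3-(dimethylamino)acrolein A7, again derived from A4. Base-mediated double condensation of both α-carbons of A6 with the two formyl-level carbons of A7, then acidification, would give phenol A5.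
- Merits: no transition metal is needed, and ketone-plus-malonaldehyde-equivalent phenol syntheses are an established reaction type.
- Weak points: as in Alternative 1, ring C is built and ring B is not, and A4 must be made first. Converting A4 into A7 means formylating an aryloxyacetic acid derivative with a chloroiminium reagent, which would also attack the open positions of the trimethoxylated ring A. A6 is an α-alkoxy ketone that self-condenses under the base required.
- Comparison: the free para-hydroxyl of A5 gains nothing, since every oxygen is freed at the end anyway. The chosen plan has the longer endgame but does not need A4.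

**Alternative 3:** Ring B is cut at B1–B2, B5–B6 and B4–B5, back to the siloxycyclobutenone A9 and the aryl ethynyl ether A10. On heating, A9 opens to a vinylketene, which adds A10 in a (2+2) sense; the new cyclobutenone opens and closes by 6π electrocyclisation (a Danheiser benzannulation) to give phenol A8 with all three rings joined.
- Merits: this is the most convergent road. It avoids the late coupling of the hindered ring A halide and delivers B4 and B5 already differentiated. On convergence and on the B1–O–A bond it is better than the chosen plan.
- Weak points: A9 has to come from the mixed squarate 5 by reduction of one specific carbonyl and silylation, so it meets the same regiochemical question as step 4 and adds a step. A10, an ynol ether on a doubly ortho-substituted electron-rich ring, takes several steps to make. The bimolecular (2+2) step demands that a fully oxygen-substituted, weakly electrophilic vinylketene be trapped by the alkyne faster than it dimerises; the chosen plan needs only a unimolecular cascade.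
- Comparison: the chosen plan sets purchasable partners, a unimolecular key step and a firmly precedented substrate class (4-alkenyl-4-alkoxycyclobutenones from squarates) against the higher convergence of this road.

Key step: step 5

Assumption: the target has no stereocentre, so no configuration needs to be set; the single stereocentre on the route (C4 of 9) is carried racemic and is erased in step 5.

## Route

Step 1
Reactants: 1 squaric acid (3,4-dihydroxycyclobut-3-ene-1,2-dione)
Product: 2 squaric acid dichloride (3,4-dichlorocyclobut-3-ene-1,2-dione)
Conditions: (COCl)2, DMF (cat.), CH2Cl2, 0 °C to rt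
Reagents that add atoms: oxalyl chloride, ClC(=O)C(=O)Cl
Why: The chloroiminium species from DMF and oxalyl chloride turns both vinylogous acid hydroxyls into vinylogous acid chlorides; this is the standard preparation of the dichloride.

Step 2
Reactants: 2 squaric acid dichloride
Product: 3 3-chloro-4-methoxycyclobut-3-ene-1,2-dione
Conditions: MeOH (1.0 equiv), CH2Cl2, −20 °C to rt
Reagents that add atoms: methanol, CO
Why: Addition–elimination of methanol at one vinylogous acid chloride carbon; the methoxy donor introduced first lowers the electrophilicity of the remaining C–Cl carbon, so one equivalent should stop at the ester chloride.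

Step 3
Reactants: 3 3-chloro-4-methoxycyclobut-3-ene-1,2-dione; 4 3,4,5-trimethoxyphenol
Product: 5 3-methoxy-4-(3,4,5-trimethoxyphenoxy)cyclobut-3-ene-1,2-dione
Conditions: Et3N, CH2Cl2, −78 to 0 °C
Reagents that add atoms: none
Why: Second addition–elimination (vinylogous O-acylation of a phenol); chloride leaves far more readily than methoxide, so the methoxy group stays, and the hard acyl-type electrophile at low temperature should take the aryloxide at oxygen and not at ring carbon.

Step 4
Reactants: 5 3-methoxy-4-(3,4,5-trimethoxyphenoxy)cyclobut-3-ene-1,2-dione; 6 ethyl vinyl ether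
Product: 9 racemic 4-(1-ethoxyvinyl)-3,4-dimethoxy-2-(3,4,5-trimethoxyphenoxy)cyclobut-2-en-1-one, via 1-ethoxyvinyllithium 7 (not isolated), via lithium cyclobutenolate adduct 8 (not isolated)
Conditions: 6, t-BuLi, THF, −78 to 0 °C; then added to 5, THF, −78 °C; then MeOTf, −78 to 0 °C; aq. NaHCO3
Reagents that add atoms: methyl triflate, COS(=O)(=O)C(F)(F)F
Why: α-Lithiation of the vinyl ether, 1,2-addition of the organolithium to a squarate carbonyl and O-alkylation of the tertiary alkoxide in the same flask; the carbonyl next to the methoxy-bearing carbon is conjugated to the weaker aryloxy donor and should be attacked in preference to the vinylogous methyl ester carbonyl, and capping with methyl triflate keeps the acid-labile adduct away from any proton source. The new quaternary centre forms racemic and is of no consequence.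

Step 5
Reactants: 9 racemic 4-(1-ethoxyvinyl)-3,4-dimethoxy-2-(3,4,5-trimethoxyphenoxy)cyclobut-2-en-1-one
Product: 12 5-ethoxy-3,4-dimethoxy-2-(3,4,5-trimethoxyphenoxy)phenol, via (Z)-dienylketene 10 (not isolated), via cyclohexa-2,4-dienone 11 (not isolated)
Conditions: PhMe (dilute, degassed), 110 °C, Ar
Reagents that add atoms: none
Why: Thermal conrotatory 4π opening of the cyclobutenone breaks the C1–C4 bond and gives vinylketene 10. The C4 methoxy donor prefers to rotate outward, which turns the 1-ethoxyvinyl group inward and places the vinyl CH2 next to the ketene carbon (the Z isomer). Thermal disrotatory 6π electrocyclisation then joins the ketene carbon (B1) to the CH2 carbon (B6), closing the six-membered ring B as dienone 11, and enolisation aromatises it irreversibly to 12. The closest known reaction type is the Moore rearrangement of squarate-derived 4-alkenyl-4-alkoxycyclobutenones to hydroquinone monoethers. No stereocentre is formed, and the one in 9 is destroyed. Regiochemistry is fixed by connectivity: the four-membered ring holds B1 to B4 in order and the enol ether supplies B5 (oxygen) and B6 (hydrogen). The needed selectivity is the inward rotation of the vinyl group; any ketene of the other geometry cannot cyclise and should reclose to 9 and re-enter the productive path. The methyl cap on the C4 oxygen blocks lactonisation onto the ketene and leaves B1 as the only free hydroxyl.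

Step 6
Reactants: 12 5-ethoxy-3,4-dimethoxy-2-(3,4,5-trimethoxyphenoxy)phenol; 13 2-iodo-1,3,5-trimethoxybenzene
Product: 14 1-ethoxy-2,3-dimethoxy-4-(3,4,5-trimethoxyphenoxy)-5-(2,4,6-trimethoxyphenoxy)benzene
Conditions: CuI (cat.), picolinic acid, K3PO4, DMSO, 100 °C, Ar
Reagents that add atoms: none
Why: Ullmann-type diaryl ether coupling; the picolinate-ligated copper system is one that accepts ortho-substituted iodides and phenols, and copper-mediated coupling of halotrimethoxybenzenes with polymethoxyphenols is the classical entry to phlorethol methyl ethers.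

Step 7
Reactants: 14 1-ethoxy-2,3-dimethoxy-4-(3,4,5-trimethoxyphenoxy)-5-(2,4,6-trimethoxyphenoxy)benzene
Product: 15 5-(2,4,6-trihydroxyphenoxy)-4-(3,4,5-trihydroxyphenoxy)benzene-1,2,3-triol
Conditions: BBr3 (excess), CH2Cl2, −78 °C to rt; then MeOH, H2O, 0 °C, Ar
Reagents that add atoms: none
Why: Lewis acid mediated cleavage of aryl alkyl ethers by bromide attack at the alkyl carbon; methyl and ethyl groups both leave as alkyl bromides, while the diaryl ether bonds offer no carbon open to substitution and should survive.

## Compound list

1 | squaric acid (3,4-dihydroxycyclobut-3-ene-1,2-dione) | OC1=C(O)C(=O)C1=O | starting material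
2 | squaric acid dichloride (3,4-dichlorocyclobut-3-ene-1,2-dione) | ClC1=C(Cl)C(=O)C1=O | intermediate
3 | 3-chloro-4-methoxycyclobut-3-ene-1,2-dione | COC1=C(Cl)C(=O)C1=O | intermediate
4 | 3,4,5-trimethoxyphenol | COc1cc(O)cc(OC)c1OC | starting material
5 | 3-methoxy-4-(3,4,5-trimethoxyphenoxy)cyclobut-3-ene-1,2-dione | COC1=C(Oc2cc(OC)c(OC)c(OC)c2)C(=O)C1=O | intermediate
6 | ethyl vinyl ether | C=COCC | starting material
7 | 1-ethoxyvinyllithium | [Li]C(=C)OCC | intermediate
8 | lithium 1-(1-ethoxyvinyl)-2-methoxy-4-oxo-3-(3,4,5-trimethoxyphenoxy)cyclobut-2-en-1-olate (racemic) | CCOC(=C)C1([O-])C(OC)=C(Oc2cc(OC)c(OC)c(OC)c2)C1=O.[Li+] | intermediate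
9 | racemic 4-(1-ethoxyvinyl)-3,4-dimethoxy-2-(3,4,5-trimethoxyphenoxy)cyclobut-2-en-1-one | CCOC(=C)C1(OC)C(OC)=C(Oc2cc(OC)c(OC)c(OC)c2)C1=O | intermediate
10 | (3Z)-5-ethoxy-3,4-dimethoxy-2-(3,4,5-trimethoxyphenoxy)hexa-1,3,5-trien-1-one | O=C=C(Oc1cc(OC)c(OC)c(OC)c1)/C(OC)=C(/OC)C(=C)OCC | intermediate
11 | 5-ethoxy-3,4-dimethoxy-2-(3,4,5-trimethoxyphenoxy)cyclohexa-2,4-dien-1-one | O=C1CC(OCC)=C(OC)C(OC)=C1Oc1cc(OC)c(OC)c(OC)c1 | intermediate
12 | 5-ethoxy-3,4-dimethoxy-2-(3,4,5-trimethoxyphenoxy)phenol | Oc1cc(OCC)c(OC)c(OC)c1Oc1cc(OC)c(OC)c(OC)c1 | intermediate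
13 | 2-iodo-1,3,5-trimethoxybenzene | COc1cc(OC)c(I)c(OC)c1 | starting material
14 | 1-ethoxy-2,3-dimethoxy-4-(3,4,5-trimethoxyphenoxy)-5-(2,4,6-trimethoxyphenoxy)benzene | COc1cc(OC)c(Oc2cc(OCC)c(OC)c(OC)c2Oc2cc(OC)c(OC)c(OC)c2)c(OC)c1 | intermediate
15 | 5-(2,4,6-trihydroxyphenoxy)-4-(3,4,5-trihydroxyphenoxy)benzene-1,2,3-triol | Oc1cc(O)c(Oc2cc(O)c(O)c(O)c2Oc2cc(O)c(O)c(O)c2)c(O)c1 | target

## Step count and risks

Total: 7 steps. Longest linear sequence: 7 steps (1 to 15); compounds 4, 6 and 13 are purchased and enter at steps 3, 4 and 6.

**Step 5 (key step).** The most likely failure is loss of the substrate before the ring opens: trace acid can hydrolyse the enol ether or ionise the doubly oxygenated C4. The electron-rich ketene 10 can also be intercepted or oligomerise, and the penta-oxygenated phenol can oxidise in air during isolation.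
Fallback, from 5 to 12: the classical hydroxy variant of the same ring expansion, with the two para oxygens told apart afterwards by sterics.
- Addition of 7 to 5 as in step 4, quenched with aqueous NH4Cl instead of methyl triflate, gives racemic 4-(1-ethoxyvinyl)-4-hydroxy-3-methoxy-2-(3,4,5-trimethoxyphenoxy)cyclobut-2-en-1-one F1.
- Thermolysis in toluene under argon should give the hydroquinone 5-ethoxy-3-methoxy-2-(3,4,5-trimethoxyphenoxy)benzene-1,4-diol F2.
- Pivaloyl chloride and pyridine should acylate the less hindered B1 hydroxyl (one ortho hydrogen) in preference to the B4 hydroxyl (flanked by two alkoxy groups), giving 5-ethoxy-4-hydroxy-3-methoxy-2-(3,4,5-trimethoxyphenoxy)phenyl pivalate F3.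
- Methylation with MeI and K2CO3 gives 5-ethoxy-3,4-dimethoxy-2-(3,4,5-trimethoxyphenoxy)phenyl pivalate F4, and NaOMe in methanol releases 12.

**Step 4.** The most likely failure is poor discrimination between the two carbonyls of 5. The donor difference between aryloxy and methoxy is smaller than the alkoxy/alkyl difference on which the usual squarate selectivity rests, and addition at the other carbonyl would carry ring C to B3. Displacement of aryloxide by addition–elimination and incomplete methylation of the hindered alkoxide are secondary risks.
Fallback, from 2 and 4 to 9: regiochemistry is set by a substitution that can only occur at one carbon.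
- Two equivalents of 4 with Et3N convert 2 into the symmetric squarate 3,4-bis(3,4,5-trimethoxyphenoxy)cyclobut-3-ene-1,2-dione F5, whose two carbonyls are equivalent.
- Addition of 7 and methyl triflate capping as in step 4 give racemic 4-(1-ethoxyvinyl)-4-methoxy-2,3-bis(3,4,5-trimethoxyphenoxy)cyclobut-2-en-1-one F6.
- One equivalent of NaOMe in MeOH/THF at low temperature should exchange only the aryloxy group on the β-carbon of the enone (C3), the sole electrophilic alkene carbon, by conjugate addition–elimination, giving 9 and returning one equivalent of 4.

**Step 6.** The most likely failure is slow reaction at the doubly ortho-substituted, electron-rich iodide, so that reductive deiodination of 13 and oxidative degradation of the electron-rich phenol under basic copper conditions outrun the coupling.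
Fallback, from 12 to 15: ring A is introduced as an activated electrophile and its third oxygen is added afterwards.
- Nucleophilic aromatic substitution of 12 on 4-fluoro-3,5-dimethoxybenzaldehyde (K2CO3, DMSO, heat) gives 4-[5-ethoxy-3,4-dimethoxy-2-(3,4,5-trimethoxyphenoxy)phenoxy]-3,5-dimethoxybenzaldehyde F7.
- Baeyer–Villiger (Dakin-type) oxidation with H2O2 and catalytic diphenyl diselenide gives 4-[5-ethoxy-3,4-dimethoxy-2-(3,4,5-trimethoxyphenoxy)phenoxy]-3,5-dimethoxyphenyl formate F8; this is the same transformation that turns 3,4,5-trimethoxybenzaldehyde into 4.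
- Methanolysis with K2CO3 gives 4-[5-ethoxy-3,4-dimethoxy-2-(3,4,5-trimethoxyphenoxy)phenoxy]-3,5-dimethoxyphenol F9, and BBr3 as in step 7 converts it into 15.

**Step 7.** The most likely failure is incomplete cleavage of nine ether groups (the ethyl group and the flanked methyl groups being slowest), giving mixtures of partially alkylated polyphenols. Oxidation of the vicinal triol rings and retention on boron residues during work-up and chromatography are further risks.
Fallback, from 14 to 15: derivatise, purify, release.
- The crude product of the BBr3 treatment is acetylated without isolation (Ac2O, pyridine) to the stable, chromatographable nonaacetate 5-(2,4,6-triacetoxyphenoxy)-4-(3,4,5-triacetoxyphenoxy)benzene-1,2,3-triyl triacetate F10.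
- Incompletely dealkylated material is separated at this stage and resubmitted.
- Acidic methanolysis of F10 (HCl in MeOH, degassed) then frees 15 without exposing it to base.

## Further compounds

F1 | step 5 | racemic 4-(1-ethoxyvinyl)-4-hydroxy-3-methoxy-2-(3,4,5-trimethoxyphenoxy)cyclobut-2-en-1-one | CCOC(=C)C1(O)C(OC)=C(Oc2cc(OC)c(OC)c(OC)c2)C1=O
F2 | step 5 | 5-ethoxy-3-methoxy-2-(3,4,5-trimethoxyphenoxy)benzene-1,4-diol | Oc1cc(OCC)c(O)c(OC)c1Oc1cc(OC)c(OC)c(OC)c1
F3 | step 5 | 5-ethoxy-4-hydroxy-3-methoxy-2-(3,4,5-trimethoxyphenoxy)phenyl pivalate | CC(C)(C)C(=O)Oc1cc(OCC)c(O)c(OC)c1Oc1cc(OC)c(OC)c(OC)c1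
F4 | step 5 | 5-ethoxy-3,4-dimethoxy-2-(3,4,5-trimethoxyphenoxy)phenyl pivalate | CC(C)(C)C(=O)Oc1cc(OCC)c(OC)c(OC)c1Oc1cc(OC)c(OC)c(OC)c1
F5 | step 4 | 3,4-bis(3,4,5-trimethoxyphenoxy)cyclobut-3-ene-1,2-dione | O=C1C(=O)C(Oc2cc(OC)c(OC)c(OC)c2)=C1Oc1cc(OC)c(OC)c(OC)c1
F6 | step 4 | racemic 4-(1-ethoxyvinyl)-4-methoxy-2,3-bis(3,4,5-trimethoxyphenoxy)cyclobut-2-en-1-one | CCOC(=C)C1(OC)C(Oc2cc(OC)c(OC)c(OC)c2)=C(Oc2cc(OC)c(OC)c(OC)c2)C1=O
F7 | step 6 | 4-[5-ethoxy-3,4-dimethoxy-2-(3,4,5-trimethoxyphenoxy)phenoxy]-3,5-dimethoxybenzaldehyde | O=Cc1cc(OC)c(Oc2cc(OCC)c(OC)c(OC)c2Oc2cc(OC)c(OC)c(OC)c2)c(OC)c1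
F8 | step 6 | 4-[5-ethoxy-3,4-dimethoxy-2-(3,4,5-trimethoxyphenoxy)phenoxy]-3,5-dimethoxyphenyl formate | O=COc1cc(OC)c(Oc2cc(OCC)c(OC)c(OC)c2Oc2cc(OC)c(OC)c(OC)c2)c(OC)c1
F9 | step 6 | 4-[5-ethoxy-3,4-dimethoxy-2-(3,4,5-trimethoxyphenoxy)phenoxy]-3,5-dimethoxyphenol | Oc1cc(OC)c(Oc2cc(OCC)c(OC)c(OC)c2Oc2cc(OC)c(OC)c(OC)c2)c(OC)c1
F10 | step 7 | 5-(2,4,6-triacetoxyphenoxy)-4-(3,4,5-triacetoxyphenoxy)benzene-1,2,3-triyl triacetate | CC(=O)Oc1cc(OC(C)=O)c(Oc2cc(OC(C)=O)c(OC(C)=O)c(OC(C)=O)c2Oc2cc(OC(C)=O)c(OC(C)=O)c(OC(C)=O)c2)c(OC(C)=O)c1
A1 | alternative 1 | 1,2,3-trimethoxy-4-(3,4,5-trimethoxyphenoxy)-5-(2,4,6-trimethoxyphenoxy)benzene | COc1cc(OC)c(Oc2cc(OC)c(OC)c(OC)c2Oc2cc(OC)c(OC)c(OC)c2)c(OC)c1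
A2 | alternative 1 | 3,4,5-trimethoxypyrylium tetrafluoroborate | COc1c[o+]cc(OC)c1OC.F[B-](F)(F)F
A3 | alternative 1 | {[2,3,4-trimethoxy-6-(2,4,6-trimethoxyphenoxy)phenoxy]methyl}triphenylphosphonium chloride | COc1cc(OC)c(Oc2cc(OC)c(OC)c(OC)c2OC[P+](c2ccccc2)(c2ccccc2)c2ccccc2)c(OC)c1.[Cl-]
A4 | alternative 1 | 2,3,4-trimethoxy-6-(2,4,6-trimethoxyphenoxy)phenol | COc1cc(OC)c(Oc2cc(OC)c(OC)c(OC)c2O)c(OC)c1
A5 | alternative 2 | 2,6-dimethoxy-4-[2,3,4-trimethoxy-6-(2,4,6-trimethoxyphenoxy)phenoxy]phenol | COc1cc(Oc2c(OC)c(OC)c(OC)cc2Oc2c(OC)cc(OC)cc2OC)cc(OC)c1O
A6 | alternative 2 | 1,3-dimethoxyacetone | COCC(=O)COC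
A7 | alternative 2 | (Z)-3-(dimethylamino)-2-[2,3,4-trimethoxy-6-(2,4,6-trimethoxyphenoxy)phenoxy]prop-2-enal | CN(C)/C=C(\Oc1c(OC)c(OC)c(OC)cc1Oc1c(OC)cc(OC)cc1OC)C=O
A8 | alternative 3 | 2-(tert-butyldimethylsilyloxy)-3-methoxy-4-(3,4,5-trimethoxyphenoxy)-5-(2,4,6-trimethoxyphenoxy)phenol | Oc1cc(Oc2c(OC)cc(OC)cc2OC)c(Oc2cc(OC)c(OC)c(OC)c2)c(OC)c1O[Si](C)(C)C(C)(C)C
A9 | alternative 3 | racemic 4-(tert-butyldimethylsilyloxy)-3-methoxy-2-(3,4,5-trimethoxyphenoxy)cyclobut-2-en-1-one | O=C1C(Oc2cc(OC)c(OC)c(OC)c2)=C(OC)C1O[Si](C)(C)C(C)(C)C
A10 | alternative 3 | 2-(ethynyloxy)-1,3,5-trimethoxybenzene | C#COc1c(OC)cc(OC)cc1OC
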